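## Structural features

The target 14 is a single cyclohexene, ring A, numbered here so that C1 carries the exocyclic benzoyloxymethyl carbon C7, C1=C2 is the double bond and C3 to C6 are four contiguous carbinol stereocentres (3R,4S,5R,6S); the same atom numbers are used for every intermediate. O3 and O4 are free and trans to each other, O5 is benzoylated and cis to O4, and the free allylic O6 is trans to O5. The fragile features are the two allylic carbinols at C3 and C6, the secondary benzoate on O5, which sits between two free hydroxyls and can migrate under base, and the primary allylic benzoate on O7, which is 1,3-related to O6. The carbon skeleton is small, so the real difficulty is regiochemical, only O5 of four secondary oxygens being acylated, together with the one stereocentre, C6, that cannot be bought. C3, C4 and C5 have the D-arabino pattern (3,4-threo, 4,5-erythro), and in a furanose form of that pentose series the oxygen that becomes O5 is the ring oxygen, so it is set apart from O3 and O4 from the first step. The key step exploits the position of C6 between the alkene carbon C1 and the benzoylated C5: an alkenyl metal at C1 that adds to a C6 aldehyde forms the C1–C6 bond, closes ring A and creates C6 in one operation. For that closure the C1=C2 alkene must hold C3 and the metal on the same side, which corresponds to a Z iodoalkene with iodine cis to C3.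

## Logic of the disconnections

**14 ⇒ 13.** The bonds cut are O3–Si and O4–Si. All C–O and acyl bonds of 14 are thus in place before the most migration-prone compound is unveiled, and no selective benzoylation of a polyol is ever needed. The demand on the forward step is a fast, weakly acidic, base-free cleavage. Triethylsilyl ethers meet it. Benzyl-type ethers would need an oxidant next to two allylic carbinols at the end and aqueous acid or strong base earlier, so they are avoided.

**13 ⇒ 11 (through 12).** The C1–C6 bond is cut. This is the only ring bond whose formation also creates the one stereocentre not available from the chiral pool. The gain is an open chain whose three stereocentres and whole acylation pattern are already fixed. The forward step must metalate the C1–I bond in the presence of two benzoates and an aldehyde, must start from the Z alkene, and must deliver O6 trans to O5.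

**11 ⇒ 10 ⇒ 9.** No skeletal bond is cut. C6 is taken back from aldehyde to alcohol and then to its silyl ether (O6–Si bond). The gain is a stable, fully protected chain. The forward steps must free the primary O6 selectively and oxidise it without moving the O5 benzoate or epimerising C5.

**9 ⇒ 7 + 8.** The two acyl C–O bonds at O5 and O7 are cut together. In 7 these are the only free hydroxyls (O5 from the opening of the furanose, O7 from reduction of the ester), so the benzoate pattern follows without any selectivity. The only demand is complete acylation of a hindered secondary alcohol.

**7 ⇒ 6.** The two C7–H bonds are removed, returning C7 to the ester level. This links the allylic alcohol to an olefination product. The hydride must spare the C–I bond and the silyl ethers.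

**6 ⇒ 3 + 5, and 5 ⇒ 4.** The C1=C2 double bond is cut, and for 5 the C1–I bond. One olefination brings in C1, C7 and the iodine and opens the furanose, releasing O5. The forward step must give the Z isomer and must not let O5 add back to the enoate.

**3 ⇒ 2 ⇒ 1.** The lactol C2–H bond and three O–Si bonds are cut. The chain C2 to C6 with C3, C4 and C5 is thus traced to a stock chiron in which O5 is the ring oxygen. The forward steps are a persilylation and a partial reduction that must stop at the lactol.

## Other disconnections considered

Alternative 1: The cut is of the C4–O and C5–O bonds at the outset, so ring A is taken back to an arene.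
- Forward key step: toluene dioxygenase (an iron-dependent arene dioxygenase used in whole cells) would add O2 across one double bond of bromobenzene A1 to give the cis-dihydrodiol A2. C4 and C5 then have the target configuration and the bromine marks C6; no ring is closed.
- Continuation: protection of the diol as an acetonide, addition of singlet oxygen across C3 and C6 anti to the acetonide, and reductive O–O cleavage with loss of HBr would lead to the γ-hydroxy enone A3. Hydroxymethylation at C1 (Morita–Baylis–Hillman type) and reduction of the C6 ketone would follow.
- In its favour: the carbocycle, two stereocentres and the absolute configuration come from one catalytic step on a commodity arene, and C3–O is expected anti to the acetonide. In ring construction and in the number of C–C bond formations (one, C1–C7) this plan is better than the chosen one.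
- Against it here: O4 and O5 emerge as an equivalent pair inside one acetonide and must later be told apart. Hydride is expected to approach the C6 ketone anti to the acetonide, which would put O6 cis to O5 and call for an inversion. The first step needs fermentation equipment.
- Comparison: structurally, the chosen plan inherits C3, C4, C5 and the distinction of O5 from 1 and leaves only C6 open; this plan inherits C4 and C5 and leaves C3, C6, C7 and the O4/O5 distinction open. Mechanistically it uses enzymatic arene oxidation, a pericyclic oxygenation and enone chemistry in place of a polar organometallic closure, at comparable overall risk. In step economy the protecting-group traffic is expected to bring it to the nine steps of the chosen plan or above.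

Alternative 2: The cut is of the C3–O and C6–O bonds together, through a peroxide bridge.
- Forward key step: singlet oxygen would add in a [4+2] fashion across C3 and C6 of the cyclohexa-1,3-diene A5 (C6=C1–C2=C3, O4/O5 as acetonide, C7 benzoate in place). A5 is reachable from shikimic acid A4 by acetonide formation on its cis-diol, ester reduction, benzoylation and elimination of the remaining hydroxyl. Attack anti to the acetonide would give the endoperoxide A6, and O–O reduction would free O3 and O6, both trans to the acetonide.
- In its favour: C3 and C6 are set in one suprafacial step by a simple steric argument, C4 and C5 come from a stock natural product, and C7 is present from the start. In control of C6 this plan is better than the chosen one, and in the origin of the carbocycle it is at least its equal.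
- Against it here: after O–O cleavage the one ring benzoate must go to O5 and not to O4. These are two oxygens of one cis-diol in nearly identical surroundings, so regioselective acylation cannot be relied on. Bicyclic endoperoxides can also rearrange to hydroxy enones under base (Kornblum–DeLaMare), and such dienes aromatise easily.
- Comparison: structurally, this plan builds the oxygenation pattern first and the acylation pattern last; the chosen plan does the reverse and benzoylates at 7, which has no other free hydroxyl. Mechanistically a pericyclic step with dependable facial control stands against a carbonyl addition whose facial control is less certain. In step economy the stereochemical part would be shorter, but the steps needed to single out O5 are expected to cancel that gain.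

Alternative 3: The cut is of the C4–O bond (with a temporary C3–O bond), that is, of an oxirane on C3–C4.
- Forward key step: a peracid, hydrogen-bonded to the free O5–H of the dienoate A7 (C5/C6 trans-diol with O6 as 4-methoxybenzyl ether), would epoxidise the more electron-rich C3=C4 bond on the face of O5 to give A8. Opening of the vinyl oxirane at the allylic C3 with inversion would then place O3 trans to O4.
- In its favour: the C5/C6 trans relation, the point of greatest doubt in the chosen plan, is present from the start (better). O5 is the only free hydroxyl in A8 and can be benzoylated at once, so the regiochemical problem is solved as cleanly as in the chosen plan (equal). Both new C–O bonds come from substrate-directed reactions of known sense.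
- Against it here: A7 is not a stock chemical. It would need a fermentation with an engineered strain followed by esterification and selective protection of O6, or a multi-step synthesis. Dienes of this kind aromatise under acid. The oxirane opening must be steered to C3. The ester must be reduced to the C7 alcohol without loss of the O5 benzoate, which forces a protecting-group exchange.
- Comparison: structurally, this plan inherits C5 and C6 and builds C3 and C4; the chosen plan inherits C3, C4, C5 and builds C6. Mechanistically it rests on directed epoxidation and SN2 opening and needs no transition metal. In step economy it could match the chosen plan from A7 onwards, but the supply of A7 adds steps that the purchase of 1 does not.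

Key step: step 8

Remark: 1 is taken as a catalogue compound (the C1-oxidised form of D-arabinose, carrying the stereocentres that become C3, C4 and C5); 3 is used as an anomeric mixture because its anomeric carbon becomes sp2 in step 3.

## Route

Step 1
Reactants: 1 D-arabinono-1,4-lactone
Product: 2 2,3,5-tris-O-(triethylsilyl)-D-arabinono-1,4-lactone
Conditions: Et3SiCl (3.6 equiv), imidazole (7 equiv), DMAP (cat.), DMF, 0 °C → rt
Reagents that add atoms: chlorotriethylsilane, CC[Si](CC)(CC)Cl
Why: Standard silylation with a silyl chloride and imidazole caps the primary and both secondary hydroxyls of the lactone; the mildly basic medium does not epimerise the α-carbon and no stereocentre is created.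

Step 2
Reactants: 2 2,3,5-tris-O-(triethylsilyl)-D-arabinono-1,4-lactone
Product: 3 2,3,5-tris-O-(triethylsilyl)-D-arabinofuranose (anomeric mixture)
Conditions: i-Bu2AlH (1.2 equiv), CH2Cl2, −78 °C; MeOH, aq. potassium sodium tartrate (KNaC4H4O6)
Reagents that add atoms: none
Why: Partial hydride reduction of a γ-lactone: at −78 °C the aluminium hemiacetal is stable and gives the lactol on work-up without over-reduction; the silyl ethers are inert and the new anomeric centre is lost again in step 3.

Step 3
Reactants: 3 2,3,5-tris-O-(triethylsilyl)-D-arabinofuranose; 4 ethyl (triphenylphosphoranylidene)acetate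
Product: 6 ethyl (Z)-2,3-dideoxy-2-iodo-4,5,7-tris-O-(triethylsilyl)-D-arabino-hept-2-enonate, via ethyl iodo(triphenylphosphoranylidene)acetate 5 (not isolated)
Conditions: 4 (1.5 equiv), N-iodosuccinimide (1.5 equiv), MeCN, −20 °C, 30 min; then 3, 0 → 50 °C
Reagents that add atoms: N-iodosuccinimide, O=C1CCC(=O)N1I
Why: One-pot iodination of the stabilised ylide 4 to 5, then Wittig olefination of the open-chain aldehyde in equilibrium with lactol 3; a stabilised ylide places the ester trans to the C3 chain, so iodine ends up on C1 cis to C3 (Z) and no stereocentre is touched. Ring opening frees O5–H (silyl ethers remain on O3, O4 and O6), and the hydroxyl is expected to stay open because the medium is neutral and the iodo-enoate is a hindered acceptor.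

Step 4
Reactants: 6 ethyl (Z)-2,3-dideoxy-2-iodo-4,5,7-tris-O-(triethylsilyl)-D-arabino-hept-2-enonate
Product: 7 (Z)-2,3-dideoxy-2-iodo-4,5,7-tris-O-(triethylsilyl)-D-arabino-hept-2-enitol (target numbering: O7–H and O5–H free)
Conditions: i-Bu2AlH (3.5 equiv), CH2Cl2, −78 → −40 °C; aq. potassium sodium tartrate (KNaC4H4O6)
Reagents that add atoms: none
Why: 1,2-Reduction of the α-iodo enoate to the allylic alcohol by i-Bu2AlH at low temperature; the alkenyl C–I bond, the Z geometry and the silyl ethers are unaffected, and the free O5–H only consumes one equivalent of hydride.

Step 5
Reactants: 7 (Z)-2,3-dideoxy-2-iodo-4,5,7-tris-O-(triethylsilyl)-D-arabino-hept-2-enitol; 8 benzoyl chloride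
Product: 9 1,6-di-O-benzoyl-(Z)-2,3-dideoxy-2-iodo-4,5,7-tris-O-(triethylsilyl)-D-arabino-hept-2-enitol (target numbering: benzoates on O5 and O7)
Conditions: 8 (3 equiv), pyridine, DMAP (0.2 equiv), CH2Cl2, 0 °C → rt
Reagents that add atoms: none
Why: Acylation with an acid chloride under nucleophilic catalysis by DMAP; O5–H and O7–H are the only free hydroxyls, so the benzoate pattern of the target is installed without any selectivity problem and without touching a stereocentre.

Step 6
Reactants: 9 1,6-di-O-benzoyl-(Z)-2,3-dideoxy-2-iodo-4,5,7-tris-O-(triethylsilyl)-D-arabino-hept-2-enitol
Product: 10 1,6-di-O-benzoyl-(Z)-2,3-dideoxy-2-iodo-4,5-bis-O-(triethylsilyl)-D-arabino-hept-2-enitol (target numbering: O6–H free)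
Conditions: HF·pyridine, pyridine, THF, −10 → 0 °C
Reagents that add atoms: none
Why: Acid fluoride cleavage of silyl ethers is governed by steric access, so the primary O6 triethylsilyl ether goes first while the secondary ethers on O3 and O4 remain; the pyridine-buffered, weakly acidic medium avoids the alkoxide that would let the O5 benzoyl group migrate to O6.

Step 7
Reactants: 10 1,6-di-O-benzoyl-(Z)-2,3-dideoxy-2-iodo-4,5-bis-O-(triethylsilyl)-D-arabino-hept-2-enitol
Product: 11 (2S,3R,4R,5Z)-2,7-bis(benzoyloxy)-6-iodo-3,4-bis[(triethylsilyl)oxy]hept-5-enal (the Z-iodoalkene aldehyde; aldehyde carbon = C6)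
Conditions: Dess–Martin periodinane (1.5 equiv), NaHCO3, CH2Cl2, 0 °C → rt; crude 11 used at once
Reagents that add atoms: none
Why: Dess–Martin oxidation of a primary alcohol under buffered, essentially neutral conditions, which preserves the α-benzoyloxy stereocentre C5 and does not induce β-elimination of the C4 silyloxy group; the aldehyde is carried on without chromatography.

Step 8
Reactants: 11 (2S,3R,4R,5Z)-2,7-bis(benzoyloxy)-6-iodo-3,4-bis[(triethylsilyl)oxy]hept-5-enal
Product: 13 [(3R,4R,5R,6S)-5-(benzoyloxy)-6-hydroxy-3,4-bis[(triethylsilyl)oxy]cyclohex-1-en-1-yl]methyl benzoate, via alkenylchromium dichloride 12 (not isolated)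
Conditions: CrCl2 (8 equiv), NiCl2 (0.1 equiv), degassed DMF, 0.005 M, 11 added over 6 h, rt; aq. NH4Cl
Reagents that add atoms: none
Why: Divalent chromium reduces NiCl2 to zerovalent nickel, which inserts into the C1–I bond with retention of the Z geometry, and transmetalation gives the trivalent alkenylchromium 12, which adds to the C6 aldehyde (Nozaki–Hiyama–Kishi reaction; closest known type: cyclisation of sugar-derived haloalkene aldehydes to cyclohexenols). Ring A closes in a 6-exo-trig mode, possible only because the Z alkene already holds C3 and the metal on the same side. The organochromium is non-basic and selective for aldehydes, so the two benzoates, the allylic C7–O bond, the silyl ethers and the epimerisable C5 are expected to survive, and high dilution suppresses intermolecular coupling. The new stereocentre C6 is under substrate control from C5 and C4: in the half-chair with the vicinal trans silyloxy groups on C3 and C4 axial, the C5 benzoate is equatorial and antiperiplanar to the forming C1–C6 bond (Felkin–Anh alignment), and the carbonyl oxygen takes the pseudoequatorial site to avoid a 1,3-diaxial contact with the C4 silyloxy group, which gives O6 trans to O5. In the other half-chair (C3 and C4 substituents equatorial, C5 benzoate axial) the carbonyl oxygen prefers the pseudoaxial site, anti to the C5–O dipole and clear of allylic strain with C7, which again gives the trans isomer. The open-chain Felkin–Anh rule cannot be used as such, because the nucleophile is tied to C4; taken alone it would predict the erythro pair, which is cis in the ring, so it is the ring transition state that secures 6S. The selectivities needed are therefore C–I over allylic C–O insertion, aldehyde over ester addition, and the 5,6-trans facial sense.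

Step 9
Reactants: 13 [(3R,4R,5R,6S)-5-(benzoyloxy)-6-hydroxy-3,4-bis[(triethylsilyl)oxy]cyclohex-1-en-1-yl]methyl benzoate
Product: 14 [(3R,4S,5R,6S)-5-(benzoyloxy)-3,4,6-trihydroxycyclohex-1-en-1-yl]methyl benzoate
Conditions: HF·pyridine, THF, 0 °C → rt
Reagents that add atoms: none
Why: Fluoride-assisted solvolysis of the two secondary triethylsilyl ethers, which are much more labile than bulkier silyl ethers; the medium is weakly acidic and free of alkoxide, so benzoyl migration from O5 or O7 to the neighbouring hydroxyls is not expected, and no stereocentre or allylic C–O bond is touched.

## Compound list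

1 | D-arabinono-1,4-lactone, (3S,4S,5R)-3,4-dihydroxy-5-(hydroxymethyl)oxolan-2-one | O=C1[C@@H](O)[C@H](O)[C@@H](CO)O1 | starting material
2 | 2,3,5-tris-O-(triethylsilyl)-D-arabinono-1,4-lactone | O=C1[C@@H](O[Si](CC)(CC)CC)[C@H](O[Si](CC)(CC)CC)[C@@H](CO[Si](CC)(CC)CC)O1 | intermediate
3 | 2,3,5-tris-O-(triethylsilyl)-D-arabinofuranose (anomeric mixture) | OC1[C@@H](O[Si](CC)(CC)CC)[C@H](O[Si](CC)(CC)CC)[C@@H](CO[Si](CC)(CC)CC)O1 | intermediate
4 | ethyl (triphenylphosphoranylidene)acetate | CCOC(=O)C=P(c1ccccc1)(c1ccccc1)c1ccccc1 | starting material
5 | ethyl iodo(triphenylphosphoranylidene)acetate (formed in the flask, not isolated) | CCOC(=O)C(I)=P(c1ccccc1)(c1ccccc1)c1ccccc1 | intermediate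
6 | ethyl (Z)-2,3-dideoxy-2-iodo-4,5,7-tris-O-(triethylsilyl)-D-arabino-hept-2-enonate (target numbering: iodine on C1 cis to C3; O5–H free; silyl ethers on O3, O4 and O6) | CCOC(=O)/C(I)=C/[C@@H](O[Si](CC)(CC)CC)[C@H](O[Si](CC)(CC)CC)[C@H](O)CO[Si](CC)(CC)CC | intermediate
7 | (Z)-2,3-dideoxy-2-iodo-4,5,7-tris-O-(triethylsilyl)-D-arabino-hept-2-enitol | OC/C(I)=C/[C@@H](O[Si](CC)(CC)CC)[C@H](O[Si](CC)(CC)CC)[C@H](O)CO[Si](CC)(CC)CC | intermediate
8 | benzoyl chloride | O=C(Cl)c1ccccc1 | starting material
9 | 1,6-di-O-benzoyl-(Z)-2,3-dideoxy-2-iodo-4,5,7-tris-O-(triethylsilyl)-D-arabino-hept-2-enitol | O=C(OC/C(I)=C/[C@@H](O[Si](CC)(CC)CC)[C@H](O[Si](CC)(CC)CC)[C@H](OC(=O)c1ccccc1)CO[Si](CC)(CC)CC)c1ccccc1 | intermediate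
10 | 1,6-di-O-benzoyl-(Z)-2,3-dideoxy-2-iodo-4,5-bis-O-(triethylsilyl)-D-arabino-hept-2-enitol | O=C(OC/C(I)=C/[C@@H](O[Si](CC)(CC)CC)[C@H](O[Si](CC)(CC)CC)[C@H](OC(=O)c1ccccc1)CO)c1ccccc1 | intermediate
11 | (2S,3R,4R,5Z)-2,7-bis(benzoyloxy)-6-iodo-3,4-bis[(triethylsilyl)oxy]hept-5-enal | O=C(OC/C(I)=C/[C@@H](O[Si](CC)(CC)CC)[C@H](O[Si](CC)(CC)CC)[C@H](OC(=O)c1ccccc1)C=O)c1ccccc1 | intermediate
12 | alkenylchromium dichloride from 11 (trivalent chromium on C1, Z geometry retained; formed in the flask, not isolated) | O=C(OC/C([Cr](Cl)Cl)=C/[C@@H](O[Si](CC)(CC)CC)[C@H](O[Si](CC)(CC)CC)[C@H](OC(=O)c1ccccc1)C=O)c1ccccc1 | intermediate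
13 | [(3R,4R,5R,6S)-5-(benzoyloxy)-6-hydroxy-3,4-bis[(triethylsilyl)oxy]cyclohex-1-en-1-yl]methyl benzoate | O=C(OCC1=C[C@@H](O[Si](CC)(CC)CC)[C@H](O[Si](CC)(CC)CC)[C@H](OC(=O)c2ccccc2)[C@H]1O)c1ccccc1 | intermediate
14 | [(3R,4S,5R,6S)-5-(benzoyloxy)-3,4,6-trihydroxycyclohex-1-en-1-yl]methyl benzoate | O=C(OCC1=C[C@@H](O)[C@H](O)[C@H](OC(=O)c2ccccc2)[C@H]1O)c1ccccc1 | target

## Step count and least certain steps

Total step count: 9. Longest linear sequence: 9 steps (1 → 14).

**Step 8 (key step).**
- Most likely to go wrong: insufficient facial discrimination at the C6 aldehyde, because the half-chair transition states leading to the 5,6-cis alcohol may lie close to those leading to the trans alcohol. A second risk is β-elimination of the C7 benzoate from the alkenyl metal before it reaches the aldehyde.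
- Fallback, setting out from 11 and returning at 13: the cyclisation is run as in step 8 without regard to selectivity, and the 5,6-cis cyclohexenol [(3R,4R,5R,6R)-5-(benzoyloxy)-6-hydroxy-3,4-bis[(triethylsilyl)oxy]cyclohex-1-en-1-yl]methyl benzoate F1 is collected. Mitsunobu inversion with chloroacetic acid (PPh3, diisopropyl azodicarboxylate, toluene, 0 °C → rt) would give the 6S chloroacetate [(3R,4R,5R,6S)-5-(benzoyloxy)-6-(chloroacetoxy)-3,4-bis[(triethylsilyl)oxy]cyclohex-1-en-1-yl]methyl benzoate F2, since the cis benzoate on C5 cannot take part as a neighbouring group. The chloroacetyl group is then removed with thiourea and NaHCO3 in ethanol at 50 °C, conditions that leave benzoates and silyl ethers alone, and the route is rejoined at 13.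

**Step 3.**
- Most likely to go wrong: slow olefination, because the lactol releases little free aldehyde and the thermally sensitive ylide 5 may decompose first. Erosion of the Z selectivity and conjugate ring closure of the liberated O5 hydroxyl onto the enoate are further risks.
- Fallback, setting out from 3 and 4 and returning at 6: 4 is brominated with N-bromosuccinimide and the more robust ylide ethyl bromo(triphenylphosphoranylidene)acetate F3 is isolated. It is heated with 3 in toluene at 80 °C to give the Z-bromo enoate ethyl (Z)-2-bromo-2,3-dideoxy-4,5,7-tris-O-(triethylsilyl)-D-arabino-hept-2-enonate F4. Copper-catalysed halogen exchange of the Finkelstein type (NaI, CuI, trans-N,N'-dimethylcyclohexane-1,2-diamine, 1,4-dioxane, 110 °C), which proceeds with retention at an alkenyl bromide, would then give 6.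

**Step 6.**
- Most likely to go wrong: incomplete discrimination between the primary and the two secondary triethylsilyl ethers, and migration of the O5 benzoyl group to the newly freed primary hydroxyl on O6.
- Fallback, setting out from 9 and returning at 11: the primary triethylsilyl ether is oxidised directly under Swern conditions ((COCl)2, DMSO, CH2Cl2, −78 → −40 °C; then i-Pr2NEt, −78 °C). This is a known chemoselective oxidative cleavage of primary triethylsilyl ethers in the presence of secondary ones. The alcohol 10 never accumulates, so acyl migration is pre-empted, and the route is rejoined at 11. No new compound is made on this way, which is entered as F0.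

## Further compounds

F1 | step 8 | [(3R,4R,5R,6R)-5-(benzoyloxy)-6-hydroxy-3,4-bis[(triethylsilyl)oxy]cyclohex-1-en-1-yl]methyl benzoate, the C6 epimer of 13 | O=C(OCC1=C[C@@H](O[Si](CC)(CC)CC)[C@H](O[Si](CC)(CC)CC)[C@H](OC(=O)c2ccccc2)[C@@H]1O)c1ccccc1
F2 | step 8 | [(3R,4R,5R,6S)-5-(benzoyloxy)-6-(chloroacetoxy)-3,4-bis[(triethylsilyl)oxy]cyclohex-1-en-1-yl]methyl benzoate, the 6-O-chloroacetate of 13 | O=C(OCC1=C[C@@H](O[Si](CC)(CC)CC)[C@H](O[Si](CC)(CC)CC)[C@H](OC(=O)c2ccccc2)[C@H]1OC(=O)CCl)c1ccccc1
F3 | step 3 | ethyl bromo(triphenylphosphoranylidene)acetate | CCOC(=O)C(Br)=P(c1ccccc1)(c1ccccc1)c1ccccc1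
F4 | step 3 | ethyl (Z)-2-bromo-2,3-dideoxy-4,5,7-tris-O-(triethylsilyl)-D-arabino-hept-2-enonate | CCOC(=O)/C(Br)=C/[C@@H](O[Si](CC)(CC)CC)[C@H](O[Si](CC)(CC)CC)[C@H](O)CO[Si](CC)(CC)CC
F0 | step 6 | none | none
A1 | alternative 1 | bromobenzene | Brc1ccccc1
A2 | alternative 1 | (1S,2S)-3-bromocyclohexa-3,5-diene-1,2-diol | BrC1=CC=C[C@H](O)[C@@H]1O
A3 | alternative 1 | 4-hydroxy-5,6-(isopropylidenedioxy)cyclohex-2-en-1-one, hydroxyl trans to the acetonide (target numbering: C6 ketone, O3–H, O4/O5 acetonide) | O=C1C=C[C@@H](O)[C@@H]2OC(C)(C)O[C@@H]21
A4 | alternative 2 | shikimic acid, (3R,4S,5R)-3,4,5-trihydroxycyclohex-1-ene-1-carboxylic acid | O=C(O)C1=C[C@@H](O)[C@@H](O)[C@H](O)C1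
A5 | alternative 2 | benzoate of the 4,5-O-isopropylidene cyclohexa-1,3-diene (C6=C1–C2=C3, target numbering) derived from A4 | O=C(OCC1=C[C@H]2OC(C)(C)O[C@H]2C=C1)c1ccccc1
A6 | alternative 2 | C3,C6-endoperoxide of A5, peroxide bridge trans to the 4,5-acetonide | O=C(OCC1=C[C@@H]3[C@@H]2OC(C)(C)O[C@@H]2[C@H]1OO3)c1ccccc1
A7 | alternative 3 | methyl (5S,6S)-5-hydroxy-6-[(4-methoxybenzyl)oxy]cyclohexa-1,3-diene-1-carboxylate | COC(=O)C1=CC=C[C@H](O)[C@H]1OCc1ccc(OC)cc1
A8 | alternative 3 | C3–C4 epoxide of A7, oxirane cis to the C5 hydroxyl | COC(=O)C1=C[C@@H]2O[C@@H]2[C@H](O)[C@H]1OCc1ccc(OC)cc1
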